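**Plan**
- Retrosynthesis: the ten benzyl groups are removed first, then the three galloyl ester C–O bonds at O3, O4 and O5 are cut. The C3–O bond is traced back to a C2=C3 alkene (oxygen delivered from O1 through a silicon tether), and the C1–O and C4–O bonds are cut together as the two ends of an O–O bridge over a cyclohexa-1,3-diene.
- Enabling feature: on the cyclohexane ring O1 and O4 are cis-1,4 to each other and both trans to O5. This is the pattern left when a 1,2-dioxane bridge (a 2,3-dioxabicyclo[2.2.2]octene) is laid across C1 and C4 on the face away from the C5 substituent and its O–O bond is then cleaved.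
- Forward: (−)-shikimic acid supplies the carbocycle. Benzyl ester formation, 3,4-thionocarbonate formation, O5 aroylation and Corey–Winter olefination give the 1,3-diene. Singlet oxygen closes the only new (temporary) ring, thiourea opens it, and O4 is aroylated. An O1–SiHMe2 tether adds to C2=C3 and is oxidised to O3; the third aroylation and a global hydrogenolysis finish.
- Stereochemistry: C5 (R) is inherited from shikimic acid. It sends the peroxide bridge to the opposite face (C1 and C4, cis to each other through the bridge), and the O1 tether then places O3 on the face of O1 and O4.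

Key step: step 6

Remark: the target is read as 3,4,5-tri-O-galloyl-(−)-quinic acid (free 1-OH, free CO2H); ring positions follow quinic/shikimic acid numbering throughout (C1 carries the carboxyl carbon, O5 is trans to O4), and 3,4,5-tris(benzyloxy)benzoic acid is taken as purchasable.

**Step 1**
Reactants: 1 (−)-shikimic acid
Product: 2 benzyl shikimate
Conditions: BnBr, KHCO3, DMF, rt
Reagents that add atoms: benzyl bromide, BrCc1ccccc1
Why: SN2 O-alkylation of the carboxylate, the only group deprotonated by bicarbonate, gives a benzyl ester that should survive every later step and leave in the final hydrogenolysis, with no stereocentre touched.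

**Step 2**
Reactants: 2 benzyl shikimate
Product: 3 benzyl 3,4-O-thiocarbonylshikimate
Conditions: 1,1'-thiocarbonyldiimidazole (1.1 equiv), THF, rt
Reagents that add atoms: 1,1'-thiocarbonyldiimidazole, S=C(n1ccnc1)n1ccnc1
Why: Cyclic thionocarbonate formation (double acyl substitution at the thiocarbonyl carbon) should select the cis-3,4-diol, because only that pair can close a cis-fused five-membered ring on the cyclohexene, leaving the trans 5-OH free and all stereocentres intact.

**Step 3**
Reactants: 4 3,4,5-tris(benzyloxy)benzoic acid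
Product: 5 3,4,5-tris(benzyloxy)benzoyl chloride
Conditions: (COCl)2, DMF (cat.), CH2Cl2, 0 °C → rt; evaporate, use crude
Reagents that add atoms: oxalyl chloride, O=C(Cl)C(=O)Cl
Why: DMF-catalysed acid chloride formation with oxalyl chloride is routine for this acid, and the aryl benzyl ethers are inert to it.

**Step 4**
Reactants: 3 benzyl 3,4-O-thiocarbonylshikimate; 5 3,4,5-tris(benzyloxy)benzoyl chloride
Product: 6 benzyl 5-O-[3,4,5-tris(benzyloxy)benzoyl]-3,4-O-thiocarbonylshikimate
Conditions: Et3N, DMAP (cat.), CH2Cl2, 0 °C → rt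
Reagents that add atoms: none
Why: DMAP-catalysed acylation of the single free hydroxyl installs the protected O5 galloyl unit while the ring is still a simple cyclohexene, so the amine base never meets the elimination-prone dienyl ester formed in the next step.

**Step 5**
Reactants: 6 benzyl 5-O-[3,4,5-tris(benzyloxy)benzoyl]-3,4-O-thiocarbonylshikimate
Product: 7 benzyl (5R)-5-[3,4,5-tris(benzyloxy)benzoyloxy]cyclohexa-1,3-diene-1-carboxylate
Conditions: 1,3-dimethyl-2-phenyl-1,3,2-diazaphospholidine (3 equiv), THF, 40 °C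
Reagents that add atoms: none
Why: Corey–Winter olefination in its low-temperature diazaphospholidine variant: trivalent phosphorus abstracts sulfur and the resulting 2-ylidene-1,3-dioxolane loses CO2 by stereospecific syn cycloelimination, giving C3=C4 conjugated with C1=C2 at a temperature meant to keep the dienyl ester from aromatising.

**Step 6**
Reactants: 7 benzyl (5R)-5-[3,4,5-tris(benzyloxy)benzoyloxy]cyclohexa-1,3-diene-1-carboxylate; 8 dioxygen
Product: 9 benzyl 8-[3,4,5-tris(benzyloxy)benzoyloxy]-2,3-dioxabicyclo[2.2.2]oct-5-ene-1-carboxylate (peroxide bridge C1–O–O–C4 anti to the C5 ester)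
Conditions: O2, tetraphenylporphyrin (cat.), visible light, CH2Cl2, −30 °C
Reagents that add atoms: none
Why: Light-excited tetraphenylporphyrin sensitises dioxygen 8 to its singlet state, which adds as a two-atom dienophile across C1 and C4 of the ring-locked s-cis diene in a concerted suprafacial [4+2] cycloaddition, forming the C1–O and C4–O bonds together. The closest known reaction type is the photooxygenation of cyclohexa-1,3-dienes to 2,3-dioxabicyclo[2.2.2]oct-5-enes, and dienoic esters such as sorbates are known to undergo the same cycloaddition, only more slowly. The one ring closed is the six-membered 1,2-dioxane (C1–O–O–C4–C3=C2), and it closes by cycloaddition, both ends bonding in the same event from the same face, not by an exo or endo cyclisation. The new stereocentres C1 and C4 are necessarily cis to each other because one O–O unit spans them, and their sense is set by the existing C5 centre, whose allylic aroyloxy group shields its own face sterically and repels the electrophilic oxidant, so the bridge should form anti to O5. The step needs this facial selectivity and [4+2] addition in preference to Schenck ene hydroperoxidation at the C5–H and C6–H2 allylic hydrogens; the first rests on the C5 ester and the second on the cisoid geometry enforced by the ring, helped by low temperature and a weakly polar solvent. Because the ester on C1 lowers the rate, long irradiation at low temperature is planned, to which the peroxide and the benzyl ethers should be inert.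

**Step 7**
Reactants: 9 benzyl 8-[3,4,5-tris(benzyloxy)benzoyloxy]-2,3-dioxabicyclo[2.2.2]oct-5-ene-1-carboxylate
Product: 10 benzyl (1R,4R,5R)-1,4-dihydroxy-5-[3,4,5-tris(benzyloxy)benzoyloxy]cyclohex-2-ene-1-carboxylate
Conditions: thiourea, MeOH/CH2Cl2 (moist), 0 °C → rt
Reagents that add atoms: none
Why: Thiourea reduction of the O–O bond is the standard neutral conversion of bicyclic endoperoxides into cis-2-ene-1,4-diols; no C–O bond is broken, so C1 and C4 keep their configuration, and the neutral medium avoids a base-induced Kornblum–DeLaMare rearrangement.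

**Step 8**
Reactants: 10 benzyl (1R,4R,5R)-1,4-dihydroxy-5-[3,4,5-tris(benzyloxy)benzoyloxy]cyclohex-2-ene-1-carboxylate; 5 3,4,5-tris(benzyloxy)benzoyl chloride
Product: 11 benzyl (1R,4R,5R)-1-hydroxy-4,5-bis[3,4,5-tris(benzyloxy)benzoyloxy]cyclohex-2-ene-1-carboxylate
Conditions: 5 (1.1 equiv), Et3N, DMAP (cat.), CH2Cl2, 0 °C
Reagents that add atoms: none
Why: DMAP-catalysed acylation should pick the secondary allylic 4-OH over the tertiary 1-OH, which is hindered and deactivated as an α-hydroxy ester; a prior O5→O4 acyl shift would be harmless because both oxygens end with the same acyl group.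

**Step 9**
Reactants: 11 benzyl (1R,4R,5R)-1-hydroxy-4,5-bis[3,4,5-tris(benzyloxy)benzoyloxy]cyclohex-2-ene-1-carboxylate
Product: 12 benzyl (1R,4R,5R)-1-(dimethylsilyloxy)-4,5-bis[3,4,5-tris(benzyloxy)benzoyloxy]cyclohex-2-ene-1-carboxylate
Conditions: Me2SiHCl, Et3N, DMAP (cat.), CH2Cl2, 0 °C → rt; filter, concentrate, use crude
Reagents that add atoms: chlorodimethylsilane, C[SiH](C)Cl
Why: O-silylation with the small chlorodimethylsilane should reach the tertiary hydroxyl, the only OH left, and so places an Si–H bond on the O1 face of the ring next to C2=C3.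

**Step 10**
Reactants: 12 benzyl (1R,4R,5R)-1-(dimethylsilyloxy)-4,5-bis[3,4,5-tris(benzyloxy)benzoyloxy]cyclohex-2-ene-1-carboxylate
Product: 14 benzyl 4,5-di-O-[3,4,5-tris(benzyloxy)benzoyl]quinate, via cyclic siloxane 13 (not isolated)
Conditions: Pt2[(CH2=CHSiMe2)2O]3 (zerovalent platinum, cat.), toluene, 60 °C; then 30% aq. H2O2, KF, KHCO3, THF, 0 °C → rt
Reagents that add atoms: hydrogen peroxide, OO
Why: Platinum-catalysed intramolecular hydrosilylation of the allylic hydrosilyl ether should close the five-membered oxasilolane in the 5-endo sense (the alternative is a four-membered ring), so silicon bonds to C3 and hydrogen to C2 by syn addition on the face of O1, and Tamao oxidation then replaces C3–Si by C3–OH with retention, which sets C3 cis to O1 and O4.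

**Step 11**
Reactants: 14 benzyl 4,5-di-O-[3,4,5-tris(benzyloxy)benzoyl]quinate; 5 3,4,5-tris(benzyloxy)benzoyl chloride
Product: 15 benzyl 3,4,5-tri-O-[3,4,5-tris(benzyloxy)benzoyl]quinate
Conditions: 5 (1.3 equiv), Et3N, DMAP, CH2Cl2, 0 °C → rt
Reagents that add atoms: none
Why: DMAP-catalysed acylation of the remaining secondary hydroxyl should leave the hindered tertiary 1-OH free, and if an O4→O3 acyl shift occurred in step 10 the free secondary hydroxyl is acylated all the same and the same triester results.

**Step 12**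
Reactants: 15 benzyl 3,4,5-tri-O-[3,4,5-tris(benzyloxy)benzoyl]quinate
Product: 16 3,4,5-tri-O-galloyl-(−)-quinic acid (CNP0148451.1)
Conditions: H2 (1 atm), 10% Pd/C, THF/MeOH, rt
Reagents that add atoms: none
Why: Catalytic hydrogenolysis should cleave the nine aryl benzyl ethers and the benzyl ester at their benzylic C–O bonds while the aroyl esters, the tertiary alcohol and all four stereocentres stay untouched.

**Compound list**
1 | (−)-shikimic acid, (3R,4S,5R)-3,4,5-trihydroxycyclohex-1-ene-1-carboxylic acid | O[C@@H]1CC(C(=O)O)=C[C@@H](O)[C@H]1O | starting material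
2 | benzyl shikimate | O[C@@H]1CC(C(=O)OCc2ccccc2)=C[C@@H](O)[C@H]1O | intermediate
3 | benzyl 3,4-O-thiocarbonylshikimate (cis-fused cyclic thionocarbonate on O3/O4, 5-OH free) | O[C@@H]1CC(C(=O)OCc2ccccc2)=C[C@H]3OC(=S)O[C@@H]13 | intermediate
4 | 3,4,5-tris(benzyloxy)benzoic acid | O=C(O)c1cc(OCc2ccccc2)c(OCc2ccccc2)c(OCc2ccccc2)c1 | starting material
5 | 3,4,5-tris(benzyloxy)benzoyl chloride | O=C(Cl)c1cc(OCc2ccccc2)c(OCc2ccccc2)c(OCc2ccccc2)c1 | intermediate
6 | benzyl 5-O-[3,4,5-tris(benzyloxy)benzoyl]-3,4-O-thiocarbonylshikimate | O=C(O[C@@H]1CC(C(=O)OCc2ccccc2)=C[C@H]3OC(=S)O[C@@H]13)c1cc(OCc2ccccc2)c(OCc2ccccc2)c(OCc2ccccc2)c1 | intermediate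
7 | benzyl (5R)-5-[3,4,5-tris(benzyloxy)benzoyloxy]cyclohexa-1,3-diene-1-carboxylate | O=C(O[C@@H]1CC(C(=O)OCc2ccccc2)=CC=C1)c1cc(OCc2ccccc2)c(OCc2ccccc2)c(OCc2ccccc2)c1 | intermediate
8 | dioxygen (reacts as singlet oxygen) | O=O | starting material
9 | benzyl 8-[3,4,5-tris(benzyloxy)benzoyloxy]-2,3-dioxabicyclo[2.2.2]oct-5-ene-1-carboxylate, O–O bridge across C1/C4 on the face opposite the C5 ester | O=C(O[C@@H]1C[C@]2(C(=O)OCc3ccccc3)C=C[C@H]1OO2)c1cc(OCc2ccccc2)c(OCc2ccccc2)c(OCc2ccccc2)c1 | intermediate
10 | benzyl (1R,4R,5R)-1,4-dihydroxy-5-[3,4,5-tris(benzyloxy)benzoyloxy]cyclohex-2-ene-1-carboxylate (1-OH and 4-OH cis, both trans to O5) | O=C(O[C@@H]1C[C@](O)(C(=O)OCc2ccccc2)C=C[C@H]1O)c1cc(OCc2ccccc2)c(OCc2ccccc2)c(OCc2ccccc2)c1 | intermediate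
11 | benzyl (1R,4R,5R)-1-hydroxy-4,5-bis[3,4,5-tris(benzyloxy)benzoyloxy]cyclohex-2-ene-1-carboxylate | O=C(O[C@@H]1C[C@](O)(C(=O)OCc2ccccc2)C=C[C@H]1OC(=O)c1cc(OCc2ccccc2)c(OCc2ccccc2)c(OCc2ccccc2)c1)c1cc(OCc2ccccc2)c(OCc2ccccc2)c(OCc2ccccc2)c1 | intermediate
12 | benzyl (1R,4R,5R)-1-(dimethylsilyloxy)-4,5-bis[3,4,5-tris(benzyloxy)benzoyloxy]cyclohex-2-ene-1-carboxylate | O=C(O[C@@H]1C[C@](O[SiH](C)C)(C(=O)OCc2ccccc2)C=C[C@H]1OC(=O)c1cc(OCc2ccccc2)c(OCc2ccccc2)c(OCc2ccccc2)c1)c1cc(OCc2ccccc2)c(OCc2ccccc2)c(OCc2ccccc2)c1 | intermediate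
13 | cyclic siloxane: benzyl 7,7-dimethyl-2,3-bis[3,4,5-tris(benzyloxy)benzoyloxy]-6-oxa-7-silabicyclo[3.2.1]octane-5-carboxylate (O1–SiMe2–C3 bridge on the face of O4) | O=C(O[C@@H]1C[C@]2(C(=O)OCc3ccccc3)C[C@@H]([Si](C)(C)O2)[C@H]1OC(=O)c1cc(OCc3ccccc3)c(OCc3ccccc3)c(OCc3ccccc3)c1)c1cc(OCc2ccccc2)c(OCc2ccccc2)c(OCc2ccccc2)c1 | intermediate
14 | benzyl 4,5-di-O-[3,4,5-tris(benzyloxy)benzoyl]quinate (1-OH, 3-OH and O4 on one face, O5 on the other) | O=C(O[C@@H]1C[C@](O)(C(=O)OCc2ccccc2)C[C@@H](O)[C@H]1OC(=O)c1cc(OCc2ccccc2)c(OCc2ccccc2)c(OCc2ccccc2)c1)c1cc(OCc2ccccc2)c(OCc2ccccc2)c(OCc2ccccc2)c1 | intermediate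
15 | benzyl 3,4,5-tri-O-[3,4,5-tris(benzyloxy)benzoyl]quinate | O=C(O[C@@H]1C[C@](O)(C(=O)OCc2ccccc2)C[C@@H](OC(=O)c2cc(OCc3ccccc3)c(OCc3ccccc3)c(OCc3ccccc3)c2)[C@H]1OC(=O)c1cc(OCc2ccccc2)c(OCc2ccccc2)c(OCc2ccccc2)c1)c1cc(OCc2ccccc2)c(OCc2ccccc2)c(OCc2ccccc2)c1 | intermediate
16 | 3,4,5-tri-O-galloyl-(−)-quinic acid: 1-hydroxy-3,4,5-tris(3,4,5-trihydroxybenzoyloxy)cyclohexane-1-carboxylic acid with the (1S,3R,4S,5R) configuration of (−)-quinic acid | O=C(O[C@@H]1C[C@](O)(C(=O)O)C[C@@H](OC(=O)c2cc(O)c(O)c(O)c2)[C@H]1OC(=O)c1cc(O)c(O)c(O)c1)c1cc(O)c(O)c(O)c1 | target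

**Step count**
Total: 12 steps. Longest linear sequence: 11 steps from shikimic acid (steps 1, 2 and 4–12); step 3 prepares the acylating agent used in steps 4, 8 and 11.

**Steps most likely to fail**

1. Step 6 (key step). The single ester on C5 may shield its face too weakly, so that part of the oxidant adds syn to O5. The ester-deactivated diene may also react slowly enough for ene hydroperoxidation or gradual aromatisation to compete. The fallback changes the controlling group and the order of acylation; it sets out from 3 and returns at 11.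
 - O5 of 3 is silylated (TBSCl, imidazole, DMF) to benzyl 5-O-(tert-butyldimethylsilyl)-3,4-O-thiocarbonylshikimate F1.
 - The same diazaphospholidine olefination gives benzyl (5R)-5-(tert-butyldimethylsilyloxy)cyclohexa-1,3-diene-1-carboxylate F2, which has no leaving group on C5 and carries a bulkier, three-dimensional shield.
 - Photooxygenation (O2, tetraphenylporphyrin, visible light, CH2Cl2, −30 °C) should give the anti endoperoxide benzyl 8-(tert-butyldimethylsilyloxy)-2,3-dioxabicyclo[2.2.2]oct-5-ene-1-carboxylate F3.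
 - Thiourea opens it to benzyl (1R,4R,5R)-5-(tert-butyldimethylsilyloxy)-1,4-dihydroxycyclohex-2-ene-1-carboxylate F4.
 - HF·pyridine in THF removes the silyl group to give benzyl (1R,4R,5R)-1,4,5-trihydroxycyclohex-2-ene-1-carboxylate F5.
 - Both secondary hydroxyls of F5 are acylated together with 5 (2.2 equiv, Et3N, DMAP, CH2Cl2, 0 °C), which gives 11.

2. Step 10. Closure of the strained bridged siloxane on an alkene flanked by two oxygenated carbons may not occur, with loss of the Si–H group or alkene migration instead. The basic peroxide of the oxidation may also cleave or shift aroyl esters. The fallback replaces the tether by hydroxyl-directed epoxidation, trans-diaxial opening and radical dehalogenation; it sets out from 11 and returns at 14.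
 - The free 1-OH of 11 directs epoxidation (tBuOOH, VO(acac)2, CH2Cl2, rt) to its own face, giving benzyl 2,3-epoxy-1-hydroxy-4,5-bis[3,4,5-tris(benzyloxy)benzoyloxy]cyclohexane-1-carboxylate F6 (epoxide cis to O1 and O4).
 - MgI2 (Et2O/toluene, −20 °C) should open the epoxide by axial attack of iodide at C2 from the opposite face. This is the trans-diaxial mode in the chair that keeps the C1 ester and both aroyloxy groups equatorial, and it gives benzyl 2-iodo-4,5-di-O-[3,4,5-tris(benzyloxy)benzoyl]quinate F7 (iodine trans to O1 and O3, 3-OH on the face of O1 and O4).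
 - Bu3SnH with AIBN (toluene, 80 °C) removes the iodine and gives 14.

3. Step 5. The newly formed dienyl ester may lose its C5 carboxylate and aromatise under the warm, mildly basic olefination and during purification. The fallback changes the order of events, so that the leaving group is installed only after the diene exists; it sets out from 3 and returns at 7.
 - The diazaphospholidine olefination is run on the free alcohol 3 to give benzyl (5R)-5-hydroxycyclohexa-1,3-diene-1-carboxylate F8, in which hydroxide is a poor leaving group.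
 - F8 is acylated at once with 5 and pyridine in CH2Cl2 at −20 °C to give 7, which is carried into step 6 without storage.

**Further compounds**
F1 | step 6 | benzyl 5-O-(tert-butyldimethylsilyl)-3,4-O-thiocarbonylshikimate | CC(C)(C)[Si](C)(C)O[C@@H]1CC(C(=O)OCc2ccccc2)=C[C@H]3OC(=S)O[C@@H]13
F2 | step 6 | benzyl (5R)-5-(tert-butyldimethylsilyloxy)cyclohexa-1,3-diene-1-carboxylate | CC(C)(C)[Si](C)(C)O[C@@H]1CC(C(=O)OCc2ccccc2)=CC=C1
F3 | step 6 | benzyl 8-(tert-butyldimethylsilyloxy)-2,3-dioxabicyclo[2.2.2]oct-5-ene-1-carboxylate (peroxide bridge anti to the silyloxy group) | CC(C)(C)[Si](C)(C)O[C@@H]1C[C@]2(C(=O)OCc3ccccc3)C=C[C@H]1OO2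
F4 | step 6 | benzyl (1R,4R,5R)-5-(tert-butyldimethylsilyloxy)-1,4-dihydroxycyclohex-2-ene-1-carboxylate | CC(C)(C)[Si](C)(C)O[C@@H]1C[C@](O)(C(=O)OCc2ccccc2)C=C[C@H]1O
F5 | step 6 | benzyl (1R,4R,5R)-1,4,5-trihydroxycyclohex-2-ene-1-carboxylate | O[C@@H]1C[C@](O)(C(=O)OCc2ccccc2)C=C[C@H]1O
F6 | step 10 | benzyl 2,3-epoxy-1-hydroxy-4,5-bis[3,4,5-tris(benzyloxy)benzoyloxy]cyclohexane-1-carboxylate (epoxide cis to O1 and O4) | O=C(O[C@@H]1C[C@](O)(C(=O)OCc2ccccc2)[C@H]3O[C@H]3[C@H]1OC(=O)c1cc(OCc2ccccc2)c(OCc2ccccc2)c(OCc2ccccc2)c1)c1cc(OCc2ccccc2)c(OCc2ccccc2)c(OCc2ccccc2)c1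
F7 | step 10 | benzyl 2-iodo-4,5-di-O-[3,4,5-tris(benzyloxy)benzoyl]quinate (iodine trans to O1 and O3) | O=C(O[C@@H]1C[C@](O)(C(=O)OCc2ccccc2)[C@H](I)[C@@H](O)[C@H]1OC(=O)c1cc(OCc2ccccc2)c(OCc2ccccc2)c(OCc2ccccc2)c1)c1cc(OCc2ccccc2)c(OCc2ccccc2)c(OCc2ccccc2)c1
F8 | step 5 | benzyl (5R)-5-hydroxycyclohexa-1,3-diene-1-carboxylate | O[C@@H]1CC(C(=O)OCc2ccccc2)=CC=C1
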